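The readings are calculated with constants of no real substance, and the scatter is random.

At the reading of 25 h, when the flask stands where it stands and one option has to be chosen for the next 8.0 h, two chemists look at the same readings and disagree about why target has slowed.

| setting | dusk | noon | flask |
|---|---|---|---|
| starting material | 20 mM | 20 mM | 20 mM |
| second substrate | 20 mM | 20 mM | 20.0 mM |
| free catalyst | 3 mM | 3 mM | 3.0 mM |
| impurity | 3 mM | 3 mM | 3.0 mM |
| temperature | 25 °C | 10 °C | 25 °C |
| remark | the very flask that is asked about, followed so far | run made earlier |  |
| time |  |  | 25 h |

| run | time / min | target / % | starting material / % |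
|---|---|---|---|
| dusk | 240 | 24.0 | 72.7 |
| dusk | 480 | 30.7 | 70.6 |
| dusk | 720 | 33.0 | 65.4 |
| dusk | 900 | 35.5 | 64.6 |
| dusk | 1200 | 38.1 | 62.3 |
| dusk | 1500 | 39.5 | 60.2 |
| noon | 480 | 12.4 | 85.8 |
| noon | 900 | 17.1 | 82.3 |
| noon | 1500 | 20.4 | 80.8 |
| noon | 1800 | 20.6 | 79.4 |
| noon | 2400 | 20.6 | 78.8 |
| noon | 2880 | 22.0 | 76.7 |

(scatter of a reading: 1 percentage point)

- Saturday's: at 25 h raise the temperature by 25 K, then wait 8.0 h
- Friday's: change nothing and wait 8.0 h more
- Tuesday's: at 25 h take out 90 % of the target then present, then wait 8.0 h
- Wednesday's: at 25 h add free catalyst, 100 % of the amount charged, then wait 8.0 h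

- target that was removed still counts
- what was read earlier has a scatter of 1 percentage point, one standard deviation
- additions bring no volume worth counting

* target, in percent of the starting material first charged, at 25 h
* which option adds most target ("none" when 2 percentage points or less is all one gets) (Saturday's / Friday's / Tuesday's / Wednesday's / none)
* target present, with what was taken out counted in, in percent of the starting material first charged, after Saturday's
* target present, with what was taken out counted in, in percent of the starting material first charged, after Tuesday's

The dusk run, which is this flask followed so far, made 24.0 % of target in its first 240 min but 4 percentage points in its last 600 min, with 60.2 % of starting material still unconverted at the last reading.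

The first chemist reads this as an equilibrium: target over starting material at the last reading is 0.656 in the dusk run at 25 °C and 0.287 in the noon run at 10 °C, so taking out 90 % of the target in Tuesday's option should let the flask refill to the dusk ratio and give 61.0 %, with what was removed counted in.

The second chemist sees 3.0 mM of free catalyst charged against 3.0 mM of impurity, a difference of 0 mM, and calls this difference, free catalyst charged minus impurity charged, the live margin, on the view that one impurity takes one catalyst for good. With that margin the flask is running on a remnant, so removing target should bring little, whereas Wednesday's addition raises the margin to 3.00 mM and should restart the flask.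

The forecast sides with the second chemist, on the ground that “catalyst is killed by equimolar impurity”: it gives 39.5 % at 25 h, 50 % after Saturday's and 41.5 % after Tuesday's, and it names Wednesday's as best.

The flask gives 39.3 % at 25 h, 51.2 % after Saturday's and 41.3 % after Tuesday's, and Wednesday's is best, adding 53 points against 12 points for Saturday's, 2 points for Tuesday's and 1.8 points for Friday's.

    starting material + free catalyst ⇌ catalyst intermediate A (K = 7100 M⁻¹, k = 11.0 M⁻¹ min⁻¹, Ea = 62.0 kJ mol⁻¹, ΔH = −18.0 kJ mol⁻¹)
    catalyst intermediate A ⇌ free catalyst + target (K = 0.0190 M, k = 0.130 min⁻¹, Ea = 93.0 kJ mol⁻¹, ΔH = −10.0 kJ mol⁻¹)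
    second substrate + free catalyst ⇌ catalyst intermediate B (K = 120 M⁻¹, k = 77.0 M⁻¹ min⁻¹, Ea = 57.0 kJ mol⁻¹, ΔH = −23.0 kJ mol⁻¹)
    catalyst intermediate B → free catalyst + second product (k = 0.0310 min⁻¹, Ea = 82.0 kJ mol⁻¹)
    free catalyst + impurity → spent catalyst (k = 100 M⁻¹ min⁻¹, Ea = 38.0 kJ mol⁻¹)
    (constants at 25 °C)

Against the margin of 0 mM, the flask at 1500 min holds 99.0 % spent catalyst and, in its working forms together, 0.992 %, a remnant that the margin does not show and that brings 1.8 points in Friday's wait. The neighbour charged with 12 mM of free catalyst has a margin of 9.00 mM, or 75.0 % of its catalyst, and at 1500 min that neighbour holds 75.0 % as free catalyst and catalyst intermediate A, while impurity, the limiting reagent of the poisoning, stands at 0 %. That neighbour is where the first chemist's equilibrium view applies, though not at the ratio he read: its target over starting material stands at 135, far above the 0.656 of the last dusk reading and near the equilibrium constant of the whole conversion, 135, with target at 79.0 %.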